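**Retrosynthetic overview**
1. The 16-membered lactam is opened at N11–C12 (amine plus acylketene from a dioxinone, last ring formed); the C2–C7 triene comes from an ene-diyne (C3–C4 Sonogashira coupling, zinc semi-reduction).
2. Ring B (cyclohexene C19–C24) is annulated onto a ring A ketone at C20: aldol condensation with a C22 methyl ketone, then 1,2-reduction and reductive 1,3-transposition, which sets C20.
3. Key disconnection: C16–C24 and C18–C19 are made together by a Prins–pinacol ring-enlarging annulation of a cyclopentanediol acetal carrying an (E)-alkenyl carbinol; this builds the tetrahydrofuran and ring A in one operation.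
4. Enabling feature: in the tetrahydrofuran C16–O17–C18–C19–C24, O17 is flanked by C16 and C18 and C19 carries C20 of ring A; with C20 as a ketone this is a 3-acyltetrahydrofuran, and ring A (C18, C19, C20, C25, C26, C27) is a cyclopentane (C18, C27, C26, C25, C20) with C19 inserted.
5. Ring order: cyclopentane (chiral-pool enone 20) → tetrahydrofuran + ring A (key step) → ring B → macrolactam; fragments are alkyne 8, acetal 11, diyne 19 and enone 20.

Key step: step 19

Remark (numbering, read from the target SMILES left to right): C1 is the methyl on C2; C2=C3, C4=C5, C6=C7 the triene; C8 (methyl C9); C10; N11; C12 amide carbonyl; C13; C14 ketone; C15; C16–O17–C18–C19–C24 the tetrahydrofuran; ring A = C18, C19, C20, C25, C26, C27 (hydroxyls on C25 and C27); ring B = C19, C20, C21=C22, C23, C24.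
Remark (assumption): enone 20 (the D-ribose-derived building block), (bromoethynyl)triisopropylsilane and the ProPhenol ligand are taken as purchasable; in step 3 the ligand enantiomer is the one that gives the R carbinol.

**Alkyne fragment 8 (C19, C21–C24, C1–C3)**

Step 1
Reactants: 1 prop-2-yn-1-ol
Product: 2 (Z)-3-bromo-2-methylprop-2-en-1-ol
Conditions: MeMgBr (2.5 equiv), CuI (10 mol%), THF, −10 °C to rt; then N-bromosuccinimide, −30 °C
Reagents that add atoms: methylmagnesium bromide C[Mg]Br; N-bromosuccinimide O=C1CCC(=O)N1Br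
Why: Alkoxide-directed anti-carbomagnesiation places the methyl on the internal carbon and magnesium cis to CH2O, so bromination with retention should give the Z bromide that later defines the C2=C3 geometry.

Step 2
Reactants: 2 (Z)-3-bromo-2-methylprop-2-en-1-ol
Product: 3 (Z)-3-bromo-2-methylprop-2-enal
Conditions: MnO2 (activated, excess), CH2Cl2, rt
Reagents that add atoms: none
Why: Neutral allylic oxidation should give the enal without Z to E isomerisation.

Step 3
Reactants: 3 (Z)-3-bromo-2-methylprop-2-enal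
Product: 4 (3R,1Z)-1-bromo-2-methyl-5-(trimethylsilyl)pent-1-en-4-yn-3-ol
Conditions: Me3SiC≡CH, Me2Zn, ProPhenol ligand (20 mol%), Ph3PO, toluene, 4 °C
Reagents that add atoms: ethynyltrimethylsilane C#C[Si](C)(C)C
Why: Ligand-controlled addition of the zinc acetylide to the enal (catalytic asymmetric alkynylation) should set the R carbinol, whose configuration is relayed to C23 in step 4.

Step 4
Reactants: 4 (3R,1Z)-1-bromo-2-methyl-5-(trimethylsilyl)pent-1-en-4-yn-3-ol
Product: 6 (2S,3S)-3-[(Z)-1-bromoprop-1-en-2-yl]-5-(trimethylsilyl)pent-4-yn-2-ol, via mesylate 5 (not isolated)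
Conditions: MeSO2Cl, Et3N, CH2Cl2, −78 °C; then Pd(OAc)2 (5 mol%), PPh3 (5 mol%), Et2Zn (3 equiv), CH3CHO, THF, −78 to −20 °C
Reagents that add atoms: acetaldehyde CC=O
Why: Anti SN2′ attack of palladium on the propargylic mesylate, transmetalation to the allenylzinc and cyclic SE2′ addition to acetaldehyde (palladium-catalysed zinc-mediated propargylation) should form C22–C23 with net inversion and the anti relationship, which sets C23.

Step 5
Reactants: 6 (2S,3S)-3-[(Z)-1-bromoprop-1-en-2-yl]-5-(trimethylsilyl)pent-4-yn-2-ol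
Product: 8 triethyl{[(2S,3S)-3-[(Z)-1-bromoprop-1-en-2-yl]pent-4-yn-2-yl]oxy}silane, via triethylsilyl ether 7 (not isolated)
Conditions: Et3SiCl, imidazole, CH2Cl2, 0 °C; then K2CO3, MeOH, rt
Reagents that add atoms: chlorotriethylsilane CC[Si](Cl)(CC)CC
Why: Silylation followed by methanolysis of the alkynyl C–Si bond should free the terminal alkyne while the secondary triethylsilyl ether survives.

**Acetal fragment 11 (C12–C16)**

Step 6
Reactants: 9 2,2,6-trimethyl-4H-1,3-dioxin-4-one
Product: 10 2,2-dimethyl-6-methylidene-4-(trimethylsilyloxy)-6H-1,3-dioxine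
Conditions: LiN(i-Pr)2, THF, −78 °C; then Me3SiCl
Reagents that add atoms: chlorotrimethylsilane C[Si](C)(C)Cl
Why: Deprotonation of the vinylogous ester at the 6-methyl group and O-silylation give the dienol silyl ether (standard enolate silylation).

Step 7
Reactants: 10 2,2-dimethyl-6-methylidene-4-(trimethylsilyloxy)-6H-1,3-dioxine
Product: 11 6-(2,2-dimethoxyethyl)-2,2-dimethyl-4H-1,3-dioxin-4-one
Conditions: HC(OMe)3, BF3·OEt2, CH2Cl2, −78 °C
Reagents that add atoms: trimethyl orthoformate COC(OC)OC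
Why: Vinylogous Mukaiyama-type addition of the dienol ether through its terminal carbon to the dimethoxycarbenium ion should install C16 as the dimethyl acetal.

**Diyne fragment 19 (C4–C10, N11)**

Step 8
Reactants: 12 methyl (S)-3-hydroxy-2-methylpropanoate
Product: 13 methyl (S)-3-azido-2-methylpropanoate
Conditions: PPh3, diisopropyl azodicarboxylate, (PhO)2P(O)N3, THF, 0 °C to rt
Reagents that add atoms: diphenylphosphoryl azide [N-]=[N+]=NP(=O)(Oc1ccccc1)Oc1ccccc1
Why: Mitsunobu azidation occurs at the primary carbon, so the C8 stereocentre from the chiral pool is untouched.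

Step 9
Reactants: 13 methyl (S)-3-azido-2-methylpropanoate
Product: 15 methyl (S)-2-methyl-3-({[2-(trimethylsilyl)ethoxy]carbonyl}amino)propanoate, via amine 14 (not isolated)
Conditions: H2 (1 atm), Pd/C, 2,5-dioxopyrrolidin-1-yl 2-(trimethylsilyl)ethyl carbonate, EtOAc, rt
Reagents that add atoms: 2,5-dioxopyrrolidin-1-yl 2-(trimethylsilyl)ethyl carbonate C[Si](C)(C)CCOC(=O)ON1C(=O)CCC1=O
Why: Hydrogenolysis of the azide with in situ carbamoylation should trap the β-amino ester before it can self-condense.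

Step 10
Reactants: 15 methyl (S)-2-methyl-3-({[2-(trimethylsilyl)ethoxy]carbonyl}amino)propanoate
Product: 16 2-(trimethylsilyl)ethyl [(S)-2-methyl-3-oxopropyl]carbamate
Conditions: i-Bu2AlH (2.2 equiv), CH2Cl2, −78 °C
Reagents that add atoms: none
Why: Low-temperature partial reduction of the ester should stop at the aldehyde, which is used crude to protect the α-stereocentre.

Step 11
Reactants: 16 2-(trimethylsilyl)ethyl [(S)-2-methyl-3-oxopropyl]carbamate
Product: 17 2-(trimethylsilyl)ethyl [(R)-2-methylbut-3-yn-1-yl]carbamate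
Conditions: dimethyl (1-diazo-2-oxopropyl)phosphonate, K2CO3, MeOH, 0 °C to rt
Reagents that add atoms: dimethyl (1-diazo-2-oxopropyl)phosphonate CC(=O)C(=[N+]=[N-])P(=O)(OC)OC
Why: Seyferth–Gilbert homologation under carbonate/methanol conditions should give the terminal alkyne (C6≡C7) mildly enough to keep C8.

Step 12
Reactants: 17 2-(trimethylsilyl)ethyl [(R)-2-methylbut-3-yn-1-yl]carbamate
Product: 18 2-(trimethylsilyl)ethyl [(R)-2-methyl-6-(triisopropylsilyl)hexa-3,5-diyn-1-yl]carbamate
Conditions: (bromoethynyl)triisopropylsilane, CuCl (10 mol%), NH2OH·HCl, n-BuNH2, H2O/Et2O, 0 °C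
Reagents that add atoms: (bromoethynyl)triisopropylsilane CC(C)[Si](C#CBr)(C(C)C)C(C)C
Why: Cadiot–Chodkiewicz coupling should give the unsymmetrical 1,3-diyne that supplies C4–C7.

Step 13
Reactants: 18 2-(trimethylsilyl)ethyl [(R)-2-methyl-6-(triisopropylsilyl)hexa-3,5-diyn-1-yl]carbamate
Product: 19 2-(trimethylsilyl)ethyl [(R)-2-methylhexa-3,5-diyn-1-yl]carbamate
Conditions: Bu4NF (1.05 equiv), THF, −20 °C, short reaction time
Reagents that add atoms: none
Why: Fluoride cleaves the alkynyl C–Si bond much faster than the silylethyl carbamate at low temperature.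

**Main line**

Step 14
Reactants: 8 alkyne fragment; 20 (3aR,6aR)-2,2-dimethyl-3a,6a-dihydro-4H-cyclopenta[d][1,3]dioxol-4-one
Product: 21 C20 tertiary propargylic alcohol (hydroxyl cis to the dioxolane oxygens)
Conditions: 8, EtMgBr, THF, 0 °C to rt; then 20, −40 to 0 °C
Reagents that add atoms: none
Why: 1,2-Addition of the alkynylmagnesium reagent to the enone from the convex face anti to the acetonide should place the C20 hydroxyl cis to O17 and O27.

Step 15
Reactants: 21 C20 tertiary propargylic alcohol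
Product: 22 C25–C26 epoxide (cis to the C20 hydroxyl)
Conditions: VO(acac)2 (5 mol%), t-BuOOH, CH2Cl2, 0 °C to rt
Reagents that add atoms: tert-butyl hydroperoxide CC(C)(C)OO
Why: Hydroxyl-directed epoxidation of the cyclic allylic alcohol delivers oxygen syn to the C20 hydroxyl, which sets the C25–O bond cis to O17 and O27, while the alkyne and the bromoalkene are inert.

Step 16
Reactants: 22 C25–C26 epoxide
Product: 23 (E)-alkenyl diol (tertiary C20–OH and secondary C25–OH)
Conditions: LiAlH4, THF, 0 °C to rt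
Reagents that add atoms: none
Why: The alkoxyaluminate should add hydride trans across the propargylic alkyne to give the E alkene C19=C24, and external hydride should open the epoxide at the less hindered C26, leaving the C25 hydroxyl in place.

Step 17
Reactants: 23 (E)-alkenyl diol
Product: 24 C25 tert-butyldimethylsilyl ether
Conditions: t-BuMe2SiOTf (1.1 equiv), 2,6-lutidine, CH2Cl2, −78 °C
Reagents that add atoms: tert-butyldimethylsilyl trifluoromethanesulfonate CC(C)(C)[Si](C)(C)OS(=O)(=O)C(F)(F)F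
Why: At low temperature the secondary C25 hydroxyl should be silylated in preference to the tertiary C20 hydroxyl.

Step 18
Reactants: 24 C25 tert-butyldimethylsilyl ether; 11 6-(2,2-dimethoxyethyl)-2,2-dimethyl-4H-1,3-dioxin-4-one
Product: 25 dioxolane acetal of the C18/C27 diol at C16 (C16 epimers; C20–OH free)
Conditions: 11 (3 equiv), PPTS (10 mol%), CH2Cl2, 4 Å molecular sieves, rt to 35 °C
Reagents that add atoms: none
Why: Acid-catalysed transacetalisation should replace the ketal by the less hindered aldehyde-derived dioxolane, and the configuration at C16 does not matter because this carbon becomes planar in the next step.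

Step 19
Reactants: 25 dioxolane acetal
Product: 26 cis-fused tetrahydrofuran/cyclohexanone (C20 ketone; C27–OH free)
Conditions: SnCl4 (2 equiv), CH2Cl2, −78 °C to −20 °C
Reagents that add atoms: none
Why: SnCl4 opens the dioxolane at C16–O27 to the (E)-oxocarbenium ion C16=O17 (the other opening is unproductive and reversible), the (E)-alkene adds through C24 in a chair-like Prins closure with the C15 and C23 substituents equatorial (new C16–C24 bond), and the C19 cation is quenched by 1,2-shift of C18 from the carbinol carbon C20 (pinacol step, new C18–C19 bond), so that C20 becomes the ketone and O27 is released as the free hydroxyl. The closest known reaction type is the Prins–pinacol ring-enlarging tetrahydrofuran annulation of 1-alkenylcycloalkane-1,2-diol acetals. The tetrahydrofuran is closed by 6-endo Prins cyclisation followed by ring contraction (formally a suprafacial [3+2] addition of C16–O17–C18 across C19=C24), and ring A is closed by one-carbon ring expansion of the cyclopentane (C19 inserted between C18 and C20). C18 migrates with retention and fixes the absolute sense, C16 follows from the E oxocarbenium ion (C15 equatorial, cis to C27 across O17), C24 from the E alkene (C23 trans to C15 and to C20), and C19 from the suprafacial shift that enforces the cis fusion of the tetrahydrofuran with ring A. The step needs ionisation at the acetal carbon rather than at the tertiary allylic C20–O bond and Prins closure rather than proton loss from C15; the low temperature, the non-basic medium and the chair that is trans-fused to the cyclopentane (alkenyl group trans to O17) should secure this.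

Step 20
Reactants: 26 cis-fused tetrahydrofuran/cyclohexanone
Product: 27 C27 tert-butyldimethylsilyl ether
Conditions: t-BuMe2SiOTf, 2,6-lutidine, CH2Cl2, −78 to 0 °C
Reagents that add atoms: tert-butyldimethylsilyl trifluoromethanesulfonate CC(C)(C)[Si](C)(C)OS(=O)(=O)C(F)(F)F
Why: Silylation of the liberated C27 hydroxyl ensures that only C22 is oxidised in the next step.

Step 21
Reactants: 27 C27 tert-butyldimethylsilyl ether
Product: 29 C20/C22 diketone (C22 methyl ketone), via secondary alcohol 28 (not isolated)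
Conditions: IBX (3 equiv), DMSO, rt
Reagents that add atoms: none
Why: IBX in DMSO cleaves triethylsilyl ethers in the presence of tert-butyldimethylsilyl ethers and oxidises the freed secondary alcohol to the ketone.

Step 22
Reactants: 29 C20/C22 diketone
Product: 31 ring A/B enone (C20=C21–C22=O), via aldol 30 (not isolated)
Conditions: pyrrolidine (0.5 equiv), AcOH (0.5 equiv), toluene, rt to 50 °C
Reagents that add atoms: none
Why: The enamine of the methyl ketone (C21) adds to the C20 ketone and dehydration closes ring B as the conjugated enone (intramolecular aldol condensation of a 1,5-diketone), whereas the alternative aldol from C25 onto C22 could only dehydrate to a bridgehead alkene and stays reversible.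

Step 23
Reactants: 31 ring A/B enone
Product: 32 C22 allylic alcohol (hydroxyl cis to the C23 bromoalkenyl group)
Conditions: LiBH(s-Bu)3, THF, −78 °C
Reagents that add atoms: none
Why: The bulky hydride should reduce the β,β-disubstituted enone at the carbonyl from the face anti to the C23 substituent, giving the alcohol whose configuration is relayed to C20 in step 24.

Step 24
Reactants: 32 C22 allylic alcohol
Product: 35 tricyclic bromoalkene (C21=C22; C20–H cis to C19–H), via sulfonylhydrazine 33 (not isolated), via diazene 34 (not isolated)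
Conditions: 2-nitrobenzenesulfonylhydrazide, PPh3, diethyl azodicarboxylate, THF, −30 °C; then rt
Reagents that add atoms: none
Why: Mitsunobu displacement with inversion, loss of sulfinate and suprafacial retro-ene loss of N2 from the monoalkyl diazene (reductive 1,3-transposition of the allylic alcohol) should move the alkene to C21=C22 and deliver hydrogen to C20 on the face of the departing nitrogen, which sets C20.

Step 25
Reactants: 35 tricyclic bromoalkene; 19 diyne carbamate
Product: 36 ene-diyne carbamate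
Conditions: Pd(PPh3)4 (10 mol%), CuI (20 mol%), Et3N, DMF, rt to 45 °C
Reagents that add atoms: none
Why: Sonogashira coupling of the Z alkenyl bromide proceeds with retention and forms the C3–C4 bond.

Step 26
Reactants: 36 ene-diyne carbamate
Product: 37 (2Z,4Z,6Z)-triene carbamate
Conditions: Zn dust activated with Cu(OAc)2 and AgNO3, MeOH/H2O (1:1), rt to 40 °C
Reagents that add atoms: none
Why: Activated zinc reduces conjugated alkynes by cis addition of hydrogen and stops at the alkene, so both triple bonds should give Z alkenes.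

Step 27
Reactants: 37 (2Z,4Z,6Z)-triene carbamate
Product: 38 amino diol dioxinone (seco compound)
Conditions: Bu4NF (excess), THF, rt to 45 °C
Reagents that add atoms: none
Why: Fluoride removes both silyl ethers and the silylethyl carbamate (fragmentation to ethene and CO2), and the dioxinone does not acylate the free amine at this temperature.

Step 28
Reactants: 38 amino diol dioxinone
Product: 40 verticilactam C, via acylketene 39 (not isolated)
Conditions: toluene (0.5 mM), 110 °C
Reagents that add atoms: none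
Why: Thermal retro-[4+2] of the dioxinone releases acetone and an acylketene that the primary amine should capture faster than the hydroxyls at high dilution, closing the 16-membered β-keto lactam.

**Compound list**
1 | prop-2-yn-1-ol | C#CCO | starting material
2 | (Z)-3-bromo-2-methylprop-2-en-1-ol | OC/C(C)=C\Br | intermediate
3 | (Z)-3-bromo-2-methylprop-2-enal | O=C/C(C)=C\Br | intermediate
4 | (3R,1Z)-1-bromo-2-methyl-5-(trimethylsilyl)pent-1-en-4-yn-3-ol | C[Si](C)(C)C#C[C@@H](O)/C(C)=C\Br | intermediate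
5 | methanesulfonate of 4 | C[Si](C)(C)C#C[C@@H](OS(C)(=O)=O)/C(C)=C\Br | intermediate
6 | (2S,3S)-3-[(Z)-1-bromoprop-1-en-2-yl]-5-(trimethylsilyl)pent-4-yn-2-ol | C[Si](C)(C)C#C[C@H]([C@H](C)O)/C(C)=C\Br | intermediate
7 | triethylsilyl ether of 6 | C[Si](C)(C)C#C[C@H]([C@H](C)O[Si](CC)(CC)CC)/C(C)=C\Br | intermediate
8 | triethyl{[(2S,3S)-3-[(Z)-1-bromoprop-1-en-2-yl]pent-4-yn-2-yl]oxy}silane | C#C[C@H]([C@H](C)O[Si](CC)(CC)CC)/C(C)=C\Br | intermediate
9 | 2,2,6-trimethyl-4H-1,3-dioxin-4-one | CC1=CC(=O)OC(C)(C)O1 | starting material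
10 | 2,2-dimethyl-6-methylidene-4-(trimethylsilyloxy)-6H-1,3-dioxine | C=C1C=C(O[Si](C)(C)C)OC(C)(C)O1 | intermediate
11 | 6-(2,2-dimethoxyethyl)-2,2-dimethyl-4H-1,3-dioxin-4-one | COC(OC)CC1=CC(=O)OC(C)(C)O1 | intermediate
12 | methyl (S)-3-hydroxy-2-methylpropanoate | COC(=O)[C@@H](C)CO | starting material
13 | methyl (S)-3-azido-2-methylpropanoate | COC(=O)[C@@H](C)CN=[N+]=[N-] | intermediate
14 | methyl (S)-3-amino-2-methylpropanoate | COC(=O)[C@@H](C)CN | intermediate
15 | methyl (S)-2-methyl-3-({[2-(trimethylsilyl)ethoxy]carbonyl}amino)propanoate | COC(=O)[C@@H](C)CNC(=O)OCC[Si](C)(C)C | intermediate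
16 | 2-(trimethylsilyl)ethyl [(S)-2-methyl-3-oxopropyl]carbamate | O=C[C@@H](C)CNC(=O)OCC[Si](C)(C)C | intermediate
17 | 2-(trimethylsilyl)ethyl [(R)-2-methylbut-3-yn-1-yl]carbamate | C#C[C@@H](C)CNC(=O)OCC[Si](C)(C)C | intermediate
18 | 2-(trimethylsilyl)ethyl [(R)-2-methyl-6-(triisopropylsilyl)hexa-3,5-diyn-1-yl]carbamate | CC(C)[Si](C#CC#C[C@@H](C)CNC(=O)OCC[Si](C)(C)C)(C(C)C)C(C)C | intermediate
19 | 2-(trimethylsilyl)ethyl [(R)-2-methylhexa-3,5-diyn-1-yl]carbamate | C#CC#C[C@@H](C)CNC(=O)OCC[Si](C)(C)C | intermediate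
20 | (3aR,6aR)-2,2-dimethyl-3a,6a-dihydro-4H-cyclopenta[d][1,3]dioxol-4-one | CC1(C)O[C@@H]2C=CC(=O)[C@@H]2O1 | starting material
21 | C20 tertiary propargylic alcohol (1,2-adduct of 8 and 20; OH cis to the dioxolane oxygens) | CC1(C)O[C@@H]2C=C[C@@](O)(C#C[C@H]([C@H](C)O[Si](CC)(CC)CC)/C(C)=C\Br)[C@@H]2O1 | intermediate
22 | C25–C26 epoxide of 21 (epoxide cis to C20–OH) | CC1(C)O[C@@H]2[C@@H]3O[C@@H]3[C@@](O)(C#C[C@H]([C@H](C)O[Si](CC)(CC)CC)/C(C)=C\Br)[C@@H]2O1 | intermediate
23 | (E)-alkenyl diol (C20 tertiary OH, C25 secondary OH, acetonide on O17/O27) | CC1(C)O[C@@H]2C[C@H](O)[C@@](O)(/C=C/[C@H]([C@H](C)O[Si](CC)(CC)CC)/C(C)=C\Br)[C@@H]2O1 | intermediate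
24 | C25 tert-butyldimethylsilyl ether of 23 | CC1(C)O[C@@H]2C[C@H](O[Si](C)(C)C(C)(C)C)[C@@](O)(/C=C/[C@H]([C@H](C)O[Si](CC)(CC)CC)/C(C)=C\Br)[C@@H]2O1 | intermediate
25 | dioxolane acetal of the C18/C27 diol with the dioxinone aldehyde (C16 epimers, C20–OH free) | CC1(C)OC(=O)C=C(CC2O[C@@H]3C[C@H](O[Si](C)(C)C(C)(C)C)[C@@](O)(/C=C/[C@H]([C@H](C)O[Si](CC)(CC)CC)/C(C)=C\Br)[C@@H]3O2)O1 | intermediate
26 | cis-fused tetrahydrofuran/cyclohexanone (C20 ketone, C27–OH free) | CC1(C)OC(=O)C=C(C[C@@H]2O[C@H]3[C@@H]([C@H]2[C@H]([C@H](C)O[Si](CC)(CC)CC)/C(C)=C\Br)C(=O)[C@@H](O[Si](C)(C)C(C)(C)C)C[C@H]3O)O1 | intermediate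
27 | C27 tert-butyldimethylsilyl ether of 26 | CC1(C)OC(=O)C=C(C[C@@H]2O[C@H]3[C@@H]([C@H]2[C@H]([C@H](C)O[Si](CC)(CC)CC)/C(C)=C\Br)C(=O)[C@@H](O[Si](C)(C)C(C)(C)C)C[C@H]3O[Si](C)(C)C(C)(C)C)O1 | intermediate
28 | C22 secondary alcohol from 27 | CC1(C)OC(=O)C=C(C[C@@H]2O[C@H]3[C@@H]([C@H]2[C@H]([C@H](C)O)/C(C)=C\Br)C(=O)[C@@H](O[Si](C)(C)C(C)(C)C)C[C@H]3O[Si](C)(C)C(C)(C)C)O1 | intermediate
29 | C20/C22 diketone (C22 methyl ketone) | CC1(C)OC(=O)C=C(C[C@@H]2O[C@H]3[C@@H]([C@H]2[C@H](C(C)=O)/C(C)=C\Br)C(=O)[C@@H](O[Si](C)(C)C(C)(C)C)C[C@H]3O[Si](C)(C)C(C)(C)C)O1 | intermediate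
30 | aldol adduct (C20 tertiary carbinol, C22 ketone, C20 configuration not defined) | CC1(C)OC(=O)C=C(C[C@@H]2O[C@H]3[C@@H]4C(O)(CC(=O)[C@@H]([C@H]42)/C(C)=C\Br)[C@@H](O[Si](C)(C)C(C)(C)C)C[C@H]3O[Si](C)(C)C(C)(C)C)O1 | intermediate
31 | ring A/B enone (C20=C21–C22=O) | CC1(C)OC(=O)C=C(C[C@@H]2O[C@H]3[C@@H]4C(=CC(=O)[C@@H]([C@H]42)/C(C)=C\Br)[C@@H](O[Si](C)(C)C(C)(C)C)C[C@H]3O[Si](C)(C)C(C)(C)C)O1 | intermediate
32 | C22 allylic alcohol (OH cis to the C23 bromoalkenyl group) | CC1(C)OC(=O)C=C(C[C@@H]2O[C@H]3[C@@H]4C(=C[C@H](O)[C@@H]([C@H]42)/C(C)=C\Br)[C@@H](O[Si](C)(C)C(C)(C)C)C[C@H]3O[Si](C)(C)C(C)(C)C)O1 | intermediate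
33 | C22 N-(2-nitrophenylsulfonyl)hydrazine (inverted at C22) | CC1(C)OC(=O)C=C(C[C@@H]2O[C@H]3[C@@H]4C(=C[C@@H](N(N)S(=O)(=O)c5ccccc5[N+](=O)[O-])[C@@H]([C@H]42)/C(C)=C\Br)[C@@H](O[Si](C)(C)C(C)(C)C)C[C@H]3O[Si](C)(C)C(C)(C)C)O1 | intermediate
34 | C22 monoalkyl diazene | CC1(C)OC(=O)C=C(C[C@@H]2O[C@H]3[C@@H]4C(=C[C@@H](N=N)[C@@H]([C@H]42)/C(C)=C\Br)[C@@H](O[Si](C)(C)C(C)(C)C)C[C@H]3O[Si](C)(C)C(C)(C)C)O1 | intermediate
35 | tricyclic bromoalkene (C21=C22, all ring stereocentres of the target) | CC1(C)OC(=O)C=C(C[C@@H]2O[C@H]3[C@@H]4[C@@H](C=C[C@@H]([C@H]42)/C(C)=C\Br)[C@@H](O[Si](C)(C)C(C)(C)C)C[C@H]3O[Si](C)(C)C(C)(C)C)O1 | intermediate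
36 | ene-diyne carbamate | CC1(C)OC(=O)C=C(C[C@@H]2O[C@H]3[C@@H]4[C@@H](C=C[C@@H]([C@H]42)/C(C)=C\C#CC#C[C@@H](C)CNC(=O)OCC[Si](C)(C)C)[C@@H](O[Si](C)(C)C(C)(C)C)C[C@H]3O[Si](C)(C)C(C)(C)C)O1 | intermediate
37 | (2Z,4Z,6Z)-triene carbamate | CC1(C)OC(=O)C=C(C[C@@H]2O[C@H]3[C@@H]4[C@@H](C=C[C@@H]([C@H]42)/C(C)=C\C=C/C=C\[C@@H](C)CNC(=O)OCC[Si](C)(C)C)[C@@H](O[Si](C)(C)C(C)(C)C)C[C@H]3O[Si](C)(C)C(C)(C)C)O1 | intermediate
38 | amino diol dioxinone (seco compound) | CC1(C)OC(=O)C=C(C[C@@H]2O[C@H]3[C@@H]4[C@@H](C=C[C@@H]([C@H]42)/C(C)=C\C=C/C=C\[C@@H](C)CN)[C@@H](O)C[C@H]3O)O1 | intermediate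
39 | acylketene | O=C=CC(=O)C[C@@H]1O[C@H]2[C@@H]3[C@@H](C=C[C@@H]([C@H]31)/C(C)=C\C=C/C=C\[C@@H](C)CN)[C@@H](O)C[C@H]2O | intermediate
40 | verticilactam C | C/C1=C/C=C\C=C/[C@@H](C)CNC(=O)CC(=O)C[C@@H]2O[C@H]3[C@@H]4[C@@H](C=C[C@H]1[C@H]42)[C@@H](O)C[C@H]3O | target

**Step count and risks**
Total step count: 28. Longest linear sequence: 20 steps (steps 1–5, then 14–28).

Steps most likely to fail:

1. Step 19. The oxocarbenium ion may be lost before Prins closure, by proton loss from C15 or by Lewis-acid-induced reaction at the electron-rich dioxinone. Fallback: setting out from 24, transacetalisation with methyl 3,3-dimethoxypropanoate (PPTS) should give the ester acetal F1, which on the same SnCl4 treatment should rearrange to the ester hydroxy ketone F2. Silylation (t-BuMe2SiOTf, 2,6-lutidine) gives the silyl ether F3 and LiOH (THF/H2O) the carboxylic acid F4. Coupling with 2,2-dimethyl-1,3-dioxane-4,6-dione (dicyclohexylcarbodiimide, 4-dimethylaminopyridine) gives the acyl dioxanedione F5, and heating F5 with acetone in toluene (acylketene formation, capture by acetone) comes back to the route at 27. The dioxinone is then built after the key step instead of being carried through it.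

2. Step 4. The doubly activated (propargylic and allylic) mesylate may ionise or eliminate, and palladium may insert into the C–Br bond, so that material and configurational purity at C23 are lost.

3. Step 23. Hydride delivery at C22 may show poor facial selectivity; the C22 epimer would be relayed to the wrong C20 configuration (trans ring fusion) in step 24. Fallback: setting out from 31, reduction with NaBH4 and CeCl3·7H2O in MeOH (axial attack) should favour the epimeric alcohol F6. Mitsunobu inversion (4-nitrobenzoic acid, PPh3, diisopropyl azodicarboxylate) gives the inverted ester F7, and mild methanolysis (K2CO3, MeOH, 0 °C) comes back at 32.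

Further compounds
F1 | step 19 | ester acetal (methyl ester analogue of 25) | COC(=O)CC1O[C@@H]2C[C@H](O[Si](C)(C)C(C)(C)C)[C@@](O)(/C=C/[C@H]([C@H](C)O[Si](CC)(CC)CC)/C(C)=C\Br)[C@@H]2O1
F2 | step 19 | ester hydroxy ketone (methyl ester analogue of 26) | COC(=O)C[C@@H]1O[C@H]2[C@@H]([C@H]1[C@H]([C@H](C)O[Si](CC)(CC)CC)/C(C)=C\Br)C(=O)[C@@H](O[Si](C)(C)C(C)(C)C)C[C@H]2O
F3 | step 19 | C27 silyl ether of F2 | COC(=O)C[C@@H]1O[C@H]2[C@@H]([C@H]1[C@H]([C@H](C)O[Si](CC)(CC)CC)/C(C)=C\Br)C(=O)[C@@H](O[Si](C)(C)C(C)(C)C)C[C@H]2O[Si](C)(C)C(C)(C)C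
F4 | step 19 | C14 carboxylic acid | OC(=O)C[C@@H]1O[C@H]2[C@@H]([C@H]1[C@H]([C@H](C)O[Si](CC)(CC)CC)/C(C)=C\Br)C(=O)[C@@H](O[Si](C)(C)C(C)(C)C)C[C@H]2O[Si](C)(C)C(C)(C)C
F5 | step 19 | 5-acyl-2,2-dimethyl-1,3-dioxane-4,6-dione | CC1(C)OC(=O)C(C(=O)C[C@@H]2O[C@H]3[C@@H]([C@H]2[C@H]([C@H](C)O[Si](CC)(CC)CC)/C(C)=C\Br)C(=O)[C@@H](O[Si](C)(C)C(C)(C)C)C[C@H]3O[Si](C)(C)C(C)(C)C)C(=O)O1
F6 | step 23 | C22 epimer of 32 | CC1(C)OC(=O)C=C(C[C@@H]2O[C@H]3[C@@H]4C(=C[C@@H](O)[C@@H]([C@H]42)/C(C)=C\Br)[C@@H](O[Si](C)(C)C(C)(C)C)C[C@H]3O[Si](C)(C)C(C)(C)C)O1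
F7 | step 23 | C22 4-nitrobenzoate (configuration of 32) | CC1(C)OC(=O)C=C(C[C@@H]2O[C@H]3[C@@H]4C(=C[C@H](OC(=O)c5ccc(cc5)[N+](=O)[O-])[C@@H]([C@H]42)/C(C)=C\Br)[C@@H](O[Si](C)(C)C(C)(C)C)C[C@H]3O[Si](C)(C)C(C)(C)C)O1
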